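## The problem

The target **22** is made of two 2,3-trans-2,3-diaryl-2,3-dihydrobenzofurans joined by one bond. Ring A is the formyl-bearing heterocycle (O1, C2, C3, benzo carbons C3a to C7a, formyl on C5). Ring B is the second heterocycle (O1', C2', C3') and ring C its benzo ring (C3a' to C7a'), whose C4' is bonded to C3 of ring A.

There are four stereocentres, all R, in two pairs. Within each pair the 2-aryl group can be placed trans to the 3-aryl group by reversible, acid-mediated closure of the O–C2 bond, so C3 can control C2 and C3' can control C2'. The two pairs lie on opposite sides of the C3–C4' bond and neither can be relied on to control the other, so C3' and C3 each need their own source of absolute configuration.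

C3 is the hardest point. It is a methine between two ortho-substituted arenes and loses its configuration whenever it stands α to a free carbonyl group. The five phenols are oxidation-prone and must stay masked until the end, and the aldehyde must survive their unmasking. Both 2-aryl C–O bonds ionise in acid to p-oxygenated benzyl cations, which can lose a proton or be trapped by the electron-rich 3,5-dioxygenated ring.

The structure offers one opening. O1 on C7a and the formyl-bearing C5 are para, so once the formyl group is traced back to a phenol, the benzene ring of ring A has the oxygen pattern of 1,4-benzoquinone. C3 is then the α-carbon of an aldehyde whose carbonyl carbon is C2.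

## Retrosynthesis

**22 to 21.** The five O–H bonds are traced back to O–CH3 bonds in pentamethyl ether **21**. Benzyl ethers were set aside because hydrogenolysis also threatens the benzylic C2–O1 and C2'–O1' bonds and the formyl group. Silyl ethers would not pass the Lewis acid and organometallic steps. The forward step must cleave five aryl methyl ethers beside an aldehyde and two benzylic ethers.

**21 to 19.** The C5–CHO bond is cut and the formyl carbon is taken from carbon monoxide, via triflate **20**, back to phenol **19**. Carrying the formyl group from the start would require an acyl-substituted quinone, which has no reason to accept a nucleophile at the right position. The phenol at C5 is exactly what a quinone leaves behind. The forward steps are triflation of the only free hydroxyl group and a reductive carbonylation.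

**19 to 16.** The O1–C2 bond and the C2–aryl bond are cut. C2 becomes the hemiacetal carbon of lactol **16**, and the aryl group comes from 4-methoxyphenylmagnesium bromide **17** through triol **18**. Cutting at C3 instead would dismantle the stereocentre that is hardest to make. With this cut the C2 configuration follows from C3, because both carbinol epimers of **18** close through the same benzylic cation. The forward steps need an aryl transfer that does not deprotonate C3 and a ring closure under kinetic control.

**16 to 13 and 14.** The C3–C3a bond and the hemiacetal O1–C2 bond are cut together. This leaves arylacetaldehyde **13**, which holds all of ring B, and 1,4-benzoquinone **14**, which supplies the six carbons of ring A with oxygen on C7a and C5. A Friedel–Crafts or cross-coupling construction of C3–C3a would give no handle on the configuration of C3. Here a chiral amine sets it in the bond-forming step, and the hemiacetal protects it at once.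

**13 to 10 and 11.** The C4'–CH2 bond is cut to trans-bromide **10** and the two-carbon boronate **11**, through enol ether **12**. A coupling followed by hydrolysis is one step shorter than formylation, one-carbon Wittig homologation and hydrolysis, and it avoids an aryllithium next to the doubly benzylic C3'–H. The forward coupling must work next to one ortho substituent.

**10 to 6.** Bromide **10** is the more stable epimer of cis-bromide **9**. In **9** the C2'–C3' bond is cut to the diaryl carbene derived from diazo compound **8**, hydrazone **7** and ketone **6**. The carbene inserts into the benzylic C–H bond of a 4-methoxybenzyl ether, a catalytic enantioselective reaction with precedent for this pair of aryl groups. Reducing a 2,3-diarylbenzofuran would give no absolute control. The forward steps must accept a ketone with two ortho substituents.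

**6 to 1 and 2.** The O–CH2 bond of **6** leads to phenol **4** and 4-methoxybenzyl chloride **5**. Phenol **4** comes from ketone **3** by removal of the one methyl group that sits ortho to the carbonyl group. The C3a'–C3' bond of **3** is a Friedel–Crafts bond between 1-bromo-3,5-dimethoxybenzene **1** and 3,5-dimethoxybenzoyl chloride **2**. Bromine marks C4' from the first step and is inert until step 7.

## Roads not taken

**Alternative 1:** This plan cuts both carbon substituents of ring C, C4'–C3 and C3a'–C3', in one step. Fluoride (CsF) releases an aryne from silyl triflate **A2**, and the aryne inserts into the CH2–acyl bond of β-keto ester **A1** to give keto ester **A3**.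

- Merits: one step delivers ring C with all four substituents in defined positions. The acetic ester arm is C3 and C2 of ring A, so no palladium coupling at a hindered halide and no enol ether are needed.
- Weak points: no stereocentre is made. **A3** must then go through the same ring B construction as **3**, but with an acidic CH2CO2Et group ortho to the ketone. That group can condense with the ketone in base, can close a diazepinone with hydrazine and offers a competing C–H bond to a carbene. **A2** also needs several steps, whereas **3** is one step from commercial compounds.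
- Comparison: Alternative 1 is better at the C4'–CH2 bond and stores the aldehyde as a robust ester, where the chosen route spends steps 7 and 8. The chosen plan sets against this a halogen that is inert through steps 2 to 6 and a shorter way to the benzophenone. Both roads would meet at aldehyde **13** and still need the chosen key step.

**Alternative 2:** This plan cuts C2'–C3' and O1'–C2' of ring B. Base (Cs2CO3) eliminates sulfinate from benzylic sulfone **A4**. The resulting ortho-quinone methide is attacked at C3' by the ylide of chiral sulfonium salt **A5**, and the phenoxide displaces the sulfide to close ring B. The product is bromide **A6**, identical with **10**.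

- Merits: both ring B stereocentres and the trans relation come in one step, without a hindered hydrazone, a diazo compound or an epimerisation. It reaches the bromide in fewer steps than steps 1 to 6 here, which is a real advantage.
- Weak points: the chiral sulfide is used in stoichiometric amount. Addition of a semi-stabilised benzyl ylide may be reversible, which weakens reagent control. The quinone methide carries bromine next to the reacting carbon. The asymmetric version of this annulation is less established than the carbene insertion.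
- Comparison: this alternative is about ring B only and ends where the harder problem, C3 of ring A, begins. The chosen plan puts its one uncertain step there and builds ring B with a catalytic reaction of known scope. If steps 4 to 6 disappointed, the annulation could replace them without touching the rest.

**Alternative 3:** This plan cuts C3a–C7a, C4–C5 and C6–C7, so the benzene ring of ring A is built last. Cp*RuCl(cod) joins ynol-ether diyne **A7** with 3,3-diethoxyprop-1-yne **A8** to give silyl acetal **A9**.

- Merits: the formyl carbon arrives at the aldehyde oxidation level, so no triflate and no carbon monoxide are needed. No oxidisable hydroquinone appears, and C3 is never α to a carbonyl group.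
- Weak points: **A7** must already contain C2 and C3 with the right relative and absolute configuration, on an acyclic propargylic, doubly activated methine that strong base would isomerise. Making the silyl ynol ether requires such base. The position of the acetal depends on steering by the silyl group, which must later be removed under acid or fluoride.
- Comparison: Alternative 3 is better in the last steps, since hydrolysis of an acetal replaces steps 12 and 13. The chosen plan sets against this that it creates C3 by catalyst control in the step that attaches ring A, from a commercial six-carbon unit. In Alternative 3 the stereochemical problem is only moved into **A7**, whose synthesis would be the longest part of the route.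

Key step: step 9

Assumption: The enantiomer of Rh2(PTAD)4 in step 5 is the one that gives the (3R) cis isomer **9**. The (S)-diarylprolinol silyl ether is taken to cover the Re face of the E-enamine as in its other aldehyde α-functionalisations; if this sense proves reversed, the mirror-image catalyst is used and nothing else changes.

Shorthand in the steps: ArB is the ring B aryl group, (2R,3R)-3-(3,5-dimethoxyphenyl)-6-methoxy-2-(4-methoxyphenyl)-2,3-dihydro-1-benzofuran-4-yl. Full names are in the compound list.

Step 1
Reactants: 1 1-bromo-3,5-dimethoxybenzene; 2 3,5-dimethoxybenzoyl chloride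
Product: 3 (2-bromo-4,6-dimethoxyphenyl)(3,5-dimethoxyphenyl)methanone
Conditions: AlCl3, CH2Cl2, 0 °C
Reagents that add atoms: none
Why: Friedel–Crafts acylation; the acylium ion should attack C2 of 1, para to one methoxy group and ortho to the other, as other electrophiles do with 5-halo-resorcinol dimethyl ethers. The isomer acylated between the two methoxy groups is the expected minor product and is removed here; any loss of the ortho methyl group only anticipates step 2.

Step 2
Reactants: 3 (2-bromo-4,6-dimethoxyphenyl)(3,5-dimethoxyphenyl)methanone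
Product: 4 (2-bromo-6-hydroxy-4-methoxyphenyl)(3,5-dimethoxyphenyl)methanone
Conditions: BCl3, CH2Cl2, −78 → 0 °C; aq. work-up
Reagents that add atoms: none
Why: Chelation-controlled ether cleavage; BCl3 bound to the ketone oxygen should remove only the methyl group of the ortho methoxy group through a six-membered chelate. The other four methoxy groups and the bromide are out of reach.

Step 3
Reactants: 4 (2-bromo-6-hydroxy-4-methoxyphenyl)(3,5-dimethoxyphenyl)methanone; 5 4-methoxybenzyl chloride
Product: 6 {2-bromo-4-methoxy-6-[(4-methoxybenzyl)oxy]phenyl}(3,5-dimethoxyphenyl)methanone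
Conditions: K2CO3, n-Bu4NI (cat.), DMF, 60 °C
Reagents that add atoms: none
Why: Williamson ether synthesis; it installs C2' with its aryl group as a benzylic ether whose C–H bond is the insertion site of step 5.

Step 4
Reactants: 6 {2-bromo-4-methoxy-6-[(4-methoxybenzyl)oxy]phenyl}(3,5-dimethoxyphenyl)methanone
Product: 7 hydrazone of 6 (E/Z mixture)
Conditions: N2H4·H2O (excess), AcOH (cat.), n-BuOH, 110 °C
Reagents that add atoms: hydrazine (as hydrate), NN
Why: Hydrazone condensation; forcing conditions are chosen because the ketone has two ortho substituents. Ethers and the aryl bromide do not react with hydrazine.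

Step 5
Reactants: 7 hydrazone of 6
Product: 9 (2S,3R)-4-bromo-3-(3,5-dimethoxyphenyl)-6-methoxy-2-(4-methoxyphenyl)-2,3-dihydro-1-benzofuran, via diazo compound 8 (not isolated)
Conditions: MnO2, CH2Cl2, 0 °C, filtration; then Rh2(PTAD)4 (1 mol %, the antipode that furnishes (2S,3R)-9), CH2Cl2, −20 °C → rt
Reagents that add atoms: none
Why: Oxidation of the hydrazone to the diaryldiazomethane, then dirhodium-carbene 1,5-insertion into the benzylic ether C–H bond (activated by oxygen and the 4-methoxyphenyl group), forming C2'–C3'. Enantioselective insertion of diaryl carbenes into benzyl ethers is a known route to cis-2,3-diaryl-dihydrobenzofurans; the chiral carboxylate ligands set C3' and the cis relation follows from the insertion geometry.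

Step 6
Reactants: 9 (2S,3R)-4-bromo-3-(3,5-dimethoxyphenyl)-6-methoxy-2-(4-methoxyphenyl)-2,3-dihydro-1-benzofuran
Product: 10 (2R,3R)-4-bromo-3-(3,5-dimethoxyphenyl)-6-methoxy-2-(4-methoxyphenyl)-2,3-dihydro-1-benzofuran
Conditions: BF3·OEt2, CH2Cl2, 0 °C → rt
Reagents that add atoms: none
Why: Acid-mediated epimerisation at C2'; reversible heterolysis of the O1'–C2' bond gives the 4-methoxybenzyl cation, which should reclose to the more stable trans isomer. C3' takes no part and keeps the R configuration set in step 5.

Step 7
Reactants: 10 (2R,3R)-4-bromo-3-(3,5-dimethoxyphenyl)-6-methoxy-2-(4-methoxyphenyl)-2,3-dihydro-1-benzofuran; 11 (E)-2-(2-ethoxyvinyl)-4,4,5,5-tetramethyl-1,3,2-dioxaborolane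
Product: 12 (2R,3R)-3-(3,5-dimethoxyphenyl)-4-[(E)-2-ethoxyvinyl]-6-methoxy-2-(4-methoxyphenyl)-2,3-dihydro-1-benzofuran
Conditions: PdCl2(dppf) (5 mol %), K3PO4, 1,4-dioxane/H2O, 85 °C
Reagents that add atoms: none
Why: Suzuki–Miyaura coupling; the alkenylboronate brings C3 and C2 of ring A as a masked acetaldehyde. The bromide has one ortho substituent, which this catalyst tolerates, and the mild base leaves both stereocentres alone.

Step 8
Reactants: 12 (2R,3R)-3-(3,5-dimethoxyphenyl)-4-[(E)-2-ethoxyvinyl]-6-methoxy-2-(4-methoxyphenyl)-2,3-dihydro-1-benzofuran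
Product: 13 2-(ArB)acetaldehyde
Conditions: 2 M aq. HCl, THF, rt; used crude
Reagents that add atoms: water, O
Why: Enol ether hydrolysis (protonation at the benzylic carbon, hydration of the oxocarbenium ion, loss of ethanol). Dilute acid should not open ring B, and trans ring B is the stable isomer in any case; 13 is used at once because arylacetaldehydes self-condense.

Step 9
Reactants: 13 2-(ArB)acetaldehyde; 14 1,4-benzoquinone
Product: 16 (3R)-3-(ArB)-2,3-dihydro-1-benzofuran-2,5-diol (C2 epimers), via hydroquinone aldehyde 15 (not isolated)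
Conditions: 14 (1.2 equiv), (S)-2-{bis[3,5-bis(trifluoromethyl)phenyl](trimethylsilyloxy)methyl}pyrrolidine (20 mol %), EtOH/CH2Cl2/H2O, −24 °C
Reagents that add atoms: none
Why: Condensation of 13 with the amine gives the E-enamine, whose Re face at the α-carbon is covered by the diaryl(silyloxy)methyl group; 14 should therefore approach the Si face, and conjugate addition to a quinone CH forms C3–C3a with the R configuration. The adduct tautomerises to the hydroquinone and the iminium ion is hydrolysed to 15; the hydroxyl group ortho to the new bond then adds to the aldehyde (5-exo-trig hemiacetal formation, O1–C2), which removes the carbonyl group and protects the doubly benzylic C3 from enolisation. The closest known reaction type is the amine-catalysed enantioselective α-arylation of aldehydes with quinones, which ends in the same 2,3-dihydrobenzofuran-2,5-diols; an arylacetaldehyde is a less explored member of that aldehyde class. C3 is set by the catalyst, with ring B on the ortho position of the enamine aryl group as a second, weaker bias; C2 is an anomeric centre, forms as a mixture and is rebuilt in steps 10 and 11. The step needs facial selectivity, a single arylation and no redox exchange with the quinone: the first rests on the catalyst, the second on the absence of a free aldehyde in 16, the third on the hemiacetal being a 4-alkoxyphenol that is harder to oxidise than 15 and on keeping 14 near one equivalent. Unsubstituted 14 has four equivalent CH positions, so there is no regiochemical question.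

Step 10
Reactants: 16 (3R)-3-(ArB)-2,3-dihydro-1-benzofuran-2,5-diol; 17 4-methoxyphenylmagnesium bromide
Product: 18 2-[(1R)-1-(ArB)-2-hydroxy-2-(4-methoxyphenyl)ethyl]benzene-1,4-diol (carbinol epimers)
Conditions: 17 (5 equiv), CeCl3 (anhydrous), THF, −78 → −20 °C; sat. aq. NH4Cl
Reagents that add atoms: none
Why: Organocerium 1,2-addition to the lactol through its ring-opened hydroxy aldehyde; two equivalents are spent on the two hydroxyl groups. The weakly basic cerium reagent should add faster than it deprotonates C3–H, so C3 is kept; the carbinol centre forms unselectively and is erased in step 11.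

Step 11
Reactants: 18 2-[(1R)-1-(ArB)-2-hydroxy-2-(4-methoxyphenyl)ethyl]benzene-1,4-diol
Product: 19 (2R,3R)-3-(ArB)-2-(4-methoxyphenyl)-2,3-dihydro-1-benzofuran-5-ol
Conditions: p-TsOH·H2O (10 mol %), degassed CH2Cl2, 0 °C, short contact; NaHCO3 quench
Reagents that add atoms: none
Why: Acid-catalysed cyclodehydration; both carbinol epimers ionise to the same 4-methoxybenzyl cation, which the ortho hydroxyl group captures to close the five-membered ring with the C2 aryl group trans to the C3 aryl group, the favoured arrangement kinetically and thermodynamically. Catalytic acid, low temperature and a short contact time are chosen so that O-capture is not overtaken by Friedel–Crafts attack of the dimethoxyphenyl ring or by proton loss.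

Step 12
Reactants: 19 (2R,3R)-3-(ArB)-2-(4-methoxyphenyl)-2,3-dihydro-1-benzofuran-5-ol
Product: 20 (2R,3R)-3-(ArB)-2-(4-methoxyphenyl)-2,3-dihydro-1-benzofuran-5-yl trifluoromethanesulfonate
Conditions: Tf2O, pyridine, CH2Cl2, 0 °C
Reagents that add atoms: trifluoromethanesulfonic anhydride, O=S(=O)(OS(=O)(=O)C(F)(F)F)C(F)(F)F
Why: Sulfonylation of the only free hydroxyl group; it turns the oxygen left by the quinone at C5 into a leaving group.

Step 13
Reactants: 20 (2R,3R)-3-(ArB)-2-(4-methoxyphenyl)-2,3-dihydro-1-benzofuran-5-yl trifluoromethanesulfonate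
Product: 21 (2R,3R)-3-(ArB)-2-(4-methoxyphenyl)-2,3-dihydro-1-benzofuran-5-carbaldehyde
Conditions: Pd(OAc)2 (5 mol %), dppp, CO (1 atm), Et3SiH, Et3N, DMF, 70 °C
Reagents that add atoms: carbon monoxide, [C-]#[O+]
Why: Palladium-catalysed reductive carbonylation of an aryl triflate (oxidative addition, CO insertion, hydride transfer from the silane to the acylpalladium species). The conditions are neutral to weakly basic and should leave both benzylic ethers and all stereocentres untouched.

Step 14
Reactants: 21 (2R,3R)-3-(ArB)-2-(4-methoxyphenyl)-2,3-dihydro-1-benzofuran-5-carbaldehyde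
Product: 22 (2R,3R)-3-[(2R,3R)-3-(3,5-dihydroxyphenyl)-6-hydroxy-2-(4-hydroxyphenyl)-2,3-dihydro-1-benzofuran-4-yl]-2-(4-hydroxyphenyl)-2,3-dihydro-1-benzofuran-5-carbaldehyde
Conditions: BBr3, CH2Cl2, −78 → 0 °C; aq. work-up
Reagents that add atoms: none
Why: Lewis acid cleavage of the five aryl methyl ethers by bromide attack on the boron-activated methyl groups. The aldehyde is returned on aqueous work-up, and a benzylic C–O bond that opens transiently should reclose to the trans ring, the stable arrangement at both heterocycles.

## Compound list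

1 | 1-bromo-3,5-dimethoxybenzene | COc1cc(Br)cc(OC)c1 | starting material
2 | 3,5-dimethoxybenzoyl chloride | COc1cc(cc(OC)c1)C(Cl)=O | starting material
3 | (2-bromo-4,6-dimethoxyphenyl)(3,5-dimethoxyphenyl)methanone | COc1cc(OC)cc(c1)C(=O)c1c(Br)cc(OC)cc1OC | intermediate
4 | (2-bromo-6-hydroxy-4-methoxyphenyl)(3,5-dimethoxyphenyl)methanone | COc1cc(OC)cc(c1)C(=O)c1c(Br)cc(OC)cc1O | intermediate
5 | 4-methoxybenzyl chloride | COc1ccc(CCl)cc1 | starting material
6 | {2-bromo-4-methoxy-6-[(4-methoxybenzyl)oxy]phenyl}(3,5-dimethoxyphenyl)methanone | COc1ccc(COc2cc(OC)cc(Br)c2C(=O)c2cc(OC)cc(OC)c2)cc1 | intermediate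
7 | [{2-bromo-4-methoxy-6-[(4-methoxybenzyl)oxy]phenyl}(3,5-dimethoxyphenyl)methylidene]hydrazine (E/Z mixture) | NN=C(c1cc(OC)cc(OC)c1)c1c(Br)cc(OC)cc1OCc1ccc(OC)cc1 | intermediate
8 | 1-bromo-2-[diazo(3,5-dimethoxyphenyl)methyl]-5-methoxy-3-[(4-methoxybenzyl)oxy]benzene | [N-]=[N+]=C(c1cc(OC)cc(OC)c1)c1c(Br)cc(OC)cc1OCc1ccc(OC)cc1 | intermediate
9 | (2S,3R)-4-bromo-3-(3,5-dimethoxyphenyl)-6-methoxy-2-(4-methoxyphenyl)-2,3-dihydro-1-benzofuran (cis) | Brc1cc(OC)cc2c1[C@@H](c1cc(OC)cc(OC)c1)[C@@H](c1ccc(OC)cc1)O2 | intermediate
10 | (2R,3R)-4-bromo-3-(3,5-dimethoxyphenyl)-6-methoxy-2-(4-methoxyphenyl)-2,3-dihydro-1-benzofuran (trans) | Brc1cc(OC)cc2c1[C@@H](c1cc(OC)cc(OC)c1)[C@H](c1ccc(OC)cc1)O2 | intermediate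
11 | (E)-2-(2-ethoxyvinyl)-4,4,5,5-tetramethyl-1,3,2-dioxaborolane | CCO/C=C/B1OC(C)(C)C(C)(C)O1 | starting material
12 | (2R,3R)-3-(3,5-dimethoxyphenyl)-4-[(E)-2-ethoxyvinyl]-6-methoxy-2-(4-methoxyphenyl)-2,3-dihydro-1-benzofuran | CCO/C=C/c1cc(OC)cc2c1[C@@H](c1cc(OC)cc(OC)c1)[C@H](c1ccc(OC)cc1)O2 | intermediate
13 | 2-[(2R,3R)-3-(3,5-dimethoxyphenyl)-6-methoxy-2-(4-methoxyphenyl)-2,3-dihydro-1-benzofuran-4-yl]acetaldehyde | O=CCc1cc(OC)cc2c1[C@@H](c1cc(OC)cc(OC)c1)[C@H](c1ccc(OC)cc1)O2 | intermediate
14 | 1,4-benzoquinone | O=C1C=CC(=O)C=C1 | starting material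
15 | (2R)-2-(2,5-dihydroxyphenyl)-2-[(2R,3R)-3-(3,5-dimethoxyphenyl)-6-methoxy-2-(4-methoxyphenyl)-2,3-dihydro-1-benzofuran-4-yl]acetaldehyde | O=C[C@@H](c1cc(O)ccc1O)c1cc(OC)cc2c1[C@@H](c1cc(OC)cc(OC)c1)[C@H](c1ccc(OC)cc1)O2 | intermediate
16 | (3R)-3-[(2R,3R)-3-(3,5-dimethoxyphenyl)-6-methoxy-2-(4-methoxyphenyl)-2,3-dihydro-1-benzofuran-4-yl]-2,3-dihydro-1-benzofuran-2,5-diol (C2 epimers) | Oc1ccc2c(c1)[C@@H](c1cc(OC)cc3c1[C@@H](c1cc(OC)cc(OC)c1)[C@H](c1ccc(OC)cc1)O3)C(O)O2 | intermediate
17 | 4-methoxyphenylmagnesium bromide (THF solution) | COc1ccc([Mg]Br)cc1 | starting material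
18 | 2-{(1R)-1-[(2R,3R)-3-(3,5-dimethoxyphenyl)-6-methoxy-2-(4-methoxyphenyl)-2,3-dihydro-1-benzofuran-4-yl]-2-hydroxy-2-(4-methoxyphenyl)ethyl}benzene-1,4-diol (carbinol epimers) | COc1ccc(cc1)C(O)[C@@H](c1cc(O)ccc1O)c1cc(OC)cc2c1[C@@H](c1cc(OC)cc(OC)c1)[C@H](c1ccc(OC)cc1)O2 | intermediate
19 | (2R,3R)-3-[(2R,3R)-3-(3,5-dimethoxyphenyl)-6-methoxy-2-(4-methoxyphenyl)-2,3-dihydro-1-benzofuran-4-yl]-2-(4-methoxyphenyl)-2,3-dihydro-1-benzofuran-5-ol | Oc1ccc2c(c1)[C@@H](c1cc(OC)cc3c1[C@@H](c1cc(OC)cc(OC)c1)[C@H](c1ccc(OC)cc1)O3)[C@H](c1ccc(OC)cc1)O2 | intermediate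
20 | (2R,3R)-3-[(2R,3R)-3-(3,5-dimethoxyphenyl)-6-methoxy-2-(4-methoxyphenyl)-2,3-dihydro-1-benzofuran-4-yl]-2-(4-methoxyphenyl)-2,3-dihydro-1-benzofuran-5-yl trifluoromethanesulfonate | O=S(=O)(Oc1ccc2c(c1)[C@@H](c1cc(OC)cc3c1[C@@H](c1cc(OC)cc(OC)c1)[C@H](c1ccc(OC)cc1)O3)[C@H](c1ccc(OC)cc1)O2)C(F)(F)F | intermediate
21 | (2R,3R)-3-[(2R,3R)-3-(3,5-dimethoxyphenyl)-6-methoxy-2-(4-methoxyphenyl)-2,3-dihydro-1-benzofuran-4-yl]-2-(4-methoxyphenyl)-2,3-dihydro-1-benzofuran-5-carbaldehyde | O=Cc1ccc2c(c1)[C@@H](c1cc(OC)cc3c1[C@@H](c1cc(OC)cc(OC)c1)[C@H](c1ccc(OC)cc1)O3)[C@H](c1ccc(OC)cc1)O2 | intermediate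
22 | (2R,3R)-3-[(2R,3R)-3-(3,5-dihydroxyphenyl)-6-hydroxy-2-(4-hydroxyphenyl)-2,3-dihydro-1-benzofuran-4-yl]-2-(4-hydroxyphenyl)-2,3-dihydro-1-benzofuran-5-carbaldehyde | O=Cc1ccc2c(c1)[C@@H](c1cc(O)cc3c1[C@@H](c1cc(O)cc(O)c1)[C@H](c1ccc(O)cc1)O3)[C@H](c1ccc(O)cc1)O2 | target

## Step count and least certain steps

Total: 14 steps. Longest linear sequence: 14 steps (1 to 22).

**Step 9 (key step).** The enamine of 13 is conjugated and crowded, so addition to 14 may be slow. Facial selectivity may be poor if the ring B substituent ortho to the side chain opposes the catalyst. Configuration at C3 may be lost by enolisation of 15 before the hemiacetal closes. The hydroquinone stage may be oxidised by excess 14. The fallback sets out from bromide 10 and returns at aldehyde 21; it builds ring A by a different bond set and gives up catalyst control in favour of a separation.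
- Bromine–lithium exchange on 10 (n-BuLi, THF, −78 °C) and addition to 5-bromo-2-hydroxybenzaldehyde (as its phenoxide, NaH) would give 4-bromo-2-[(ArB)(hydroxy)methyl]phenol F1.
- p-TolSO2Na in aqueous formic acid would convert it into 4-bromo-2-[(ArB)(4-methylbenzenesulfonyl)methyl]phenol F2.
- Cs2CO3 and (4-methoxybenzyl)dimethylsulfonium tetrafluoroborate would release the ortho-quinone methide and close ring A by the known trans-selective [4+1] annulation. This gives (2R,3R)-5-bromo-3-(ArB)-2-(4-methoxyphenyl)-2,3-dihydro-1-benzofuran F3 and its (2S,3S) ring A diastereomer F4, which can be separated because ring B is a single enantiomer.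
- Bromine–lithium exchange on F3 and DMF would give 21.

**Step 5.** Hydrazone formation in step 4 may stall at the ketone with two ortho substituents. In step 5 the carbene flanked by bromine may form azine or insert with poor enantioselectivity, and step 6 depends on its outcome. The fallback sets out from ketone 6 and returns at 10. LiN(i-Pr)2 (THF, −78 °C → rt) would condense the benzylic ether carbanion with the ketone to 4-bromo-3-(3,5-dimethoxyphenyl)-6-methoxy-2-(4-methoxyphenyl)-1-benzofuran F5. Ionic hydrogenation (Et3SiH, TFA) would give the racemic trans-dihydrobenzofuran, that is 10 with its (2S,3S) enantiomer F6. Preparative chromatography on a chiral stationary phase would deliver 10.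

**Step 10.** The aryl metal may deprotonate C3–H of the ring-opened aldehyde and epimerise C3, or the lactol may open incompletely. The fallback sets out from 16 and returns at 18. It replaces the stoichiometric organometallic reagent by a catalytic, nearly neutral aryl transfer: 4-methoxyphenylboronic acid with [Rh(OH)(cod)]2 in dioxane/H2O, where an arylrhodium species adds to the aldehyde form. This fallback makes no compound outside the list (F0).

**Step 11.** The benzylic cation may be diverted. Friedel–Crafts attack of the 3,5-dimethoxyphenyl ring would close a seven-membered ring, proton loss would give a triarylethene, and the hydroquinone may oxidise in air. The fallback sets out from 18 and returns at 19. A Mitsunobu etherification (PPh3, DIAD, THF, 0 °C) closes O1–C2 by displacement of the activated alcohol under neutral conditions. Because 18 is a pair of carbinol epimers, it gives 19 together with (2S,3R)-3-(ArB)-2-(4-methoxyphenyl)-2,3-dihydro-1-benzofuran-5-ol F7, which is separated.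

**Step 14.** The Lewis acid may activate the formyl group toward condensation with the freed resorcinol rings, and demethylation may remain incomplete at temperatures that spare the aldehyde. The fallback sets out from triflate 20 and returns at 22; it demethylates before the aldehyde exists.
- BBr3 on 20 would give the pentaphenol triflate (2R,3R)-3-[(2R,3R)-3-(3,5-dihydroxyphenyl)-6-hydroxy-2-(4-hydroxyphenyl)-2,3-dihydro-1-benzofuran-4-yl]-2-(4-hydroxyphenyl)-2,3-dihydro-1-benzofuran-5-yl trifluoromethanesulfonate F8.
- Ac2O and pyridine would give its pentaacetate F9.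
- The carbonylation of step 13 would give the pentaacetate of 22 F10.
- K2CO3 in MeOH would remove the acetates and give 22.

## Further compounds

F1 | step 9 | 4-bromo-2-{[(2R,3R)-3-(3,5-dimethoxyphenyl)-6-methoxy-2-(4-methoxyphenyl)-2,3-dihydro-1-benzofuran-4-yl](hydroxy)methyl}phenol (carbinol epimers) | Oc1ccc(Br)cc1C(O)c1cc(OC)cc2c1[C@@H](c1cc(OC)cc(OC)c1)[C@H](c1ccc(OC)cc1)O2
F2 | step 9 | 4-bromo-2-{[(2R,3R)-3-(3,5-dimethoxyphenyl)-6-methoxy-2-(4-methoxyphenyl)-2,3-dihydro-1-benzofuran-4-yl](4-methylbenzenesulfonyl)methyl}phenol (epimers) | Oc1ccc(Br)cc1C(c1cc(OC)cc2c1[C@@H](c1cc(OC)cc(OC)c1)[C@H](c1ccc(OC)cc1)O2)S(=O)(=O)c1ccc(C)cc1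
F3 | step 9 | (2R,3R)-5-bromo-3-[(2R,3R)-3-(3,5-dimethoxyphenyl)-6-methoxy-2-(4-methoxyphenyl)-2,3-dihydro-1-benzofuran-4-yl]-2-(4-methoxyphenyl)-2,3-dihydro-1-benzofuran | Brc1ccc2c(c1)[C@@H](c1cc(OC)cc3c1[C@@H](c1cc(OC)cc(OC)c1)[C@H](c1ccc(OC)cc1)O3)[C@H](c1ccc(OC)cc1)O2
F4 | step 9 | (2S,3S)-5-bromo-3-[(2R,3R)-3-(3,5-dimethoxyphenyl)-6-methoxy-2-(4-methoxyphenyl)-2,3-dihydro-1-benzofuran-4-yl]-2-(4-methoxyphenyl)-2,3-dihydro-1-benzofuran | Brc1ccc2c(c1)[C@H](c1cc(OC)cc3c1[C@@H](c1cc(OC)cc(OC)c1)[C@H](c1ccc(OC)cc1)O3)[C@@H](c1ccc(OC)cc1)O2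
F5 | step 5 | 4-bromo-3-(3,5-dimethoxyphenyl)-6-methoxy-2-(4-methoxyphenyl)-1-benzofuran | COc1ccc(cc1)-c1oc2cc(OC)cc(Br)c2c1-c1cc(OC)cc(OC)c1
F6 | step 5 | (2S,3S)-4-bromo-3-(3,5-dimethoxyphenyl)-6-methoxy-2-(4-methoxyphenyl)-2,3-dihydro-1-benzofuran | Brc1cc(OC)cc2c1[C@H](c1cc(OC)cc(OC)c1)[C@@H](c1ccc(OC)cc1)O2
F0 | step 10 | none | none
F7 | step 11 | (2S,3R)-3-[(2R,3R)-3-(3,5-dimethoxyphenyl)-6-methoxy-2-(4-methoxyphenyl)-2,3-dihydro-1-benzofuran-4-yl]-2-(4-methoxyphenyl)-2,3-dihydro-1-benzofuran-5-ol | Oc1ccc2c(c1)[C@@H](c1cc(OC)cc3c1[C@@H](c1cc(OC)cc(OC)c1)[C@H](c1ccc(OC)cc1)O3)[C@@H](c1ccc(OC)cc1)O2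
F8 | step 14 | (2R,3R)-3-[(2R,3R)-3-(3,5-dihydroxyphenyl)-6-hydroxy-2-(4-hydroxyphenyl)-2,3-dihydro-1-benzofuran-4-yl]-2-(4-hydroxyphenyl)-2,3-dihydro-1-benzofuran-5-yl trifluoromethanesulfonate | O=S(=O)(Oc1ccc2c(c1)[C@@H](c1cc(O)cc3c1[C@@H](c1cc(O)cc(O)c1)[C@H](c1ccc(O)cc1)O3)[C@H](c1ccc(O)cc1)O2)C(F)(F)F
F9 | step 14 | pentaacetate of F8: (2R,3R)-3-[(2R,3R)-6-acetoxy-2-(4-acetoxyphenyl)-3-(3,5-diacetoxyphenyl)-2,3-dihydro-1-benzofuran-4-yl]-2-(4-acetoxyphenyl)-2,3-dihydro-1-benzofuran-5-yl trifluoromethanesulfonate | O=S(=O)(Oc1ccc2c(c1)[C@@H](c1cc(OC(C)=O)cc3c1[C@@H](c1cc(OC(C)=O)cc(OC(C)=O)c1)[C@H](c1ccc(OC(C)=O)cc1)O3)[C@H](c1ccc(OC(C)=O)cc1)O2)C(F)(F)F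
F10 | step 14 | pentaacetate of 22: (2R,3R)-3-[(2R,3R)-6-acetoxy-2-(4-acetoxyphenyl)-3-(3,5-diacetoxyphenyl)-2,3-dihydro-1-benzofuran-4-yl]-2-(4-acetoxyphenyl)-2,3-dihydro-1-benzofuran-5-carbaldehyde | O=Cc1ccc2c(c1)[C@@H](c1cc(OC(C)=O)cc3c1[C@@H](c1cc(OC(C)=O)cc(OC(C)=O)c1)[C@H](c1ccc(OC(C)=O)cc1)O3)[C@H](c1ccc(OC(C)=O)cc1)O2
A1 | alternative 1 | ethyl 3-(3,5-dimethoxyphenyl)-3-oxopropanoate | CCOC(=O)CC(=O)c1cc(OC)cc(OC)c1
A2 | alternative 1 | 3,5-dimethoxy-2-(trimethylsilyl)phenyl trifluoromethanesulfonate | COc1cc(OC)c([Si](C)(C)C)c(OS(=O)(=O)C(F)(F)F)c1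
A3 | alternative 1 | ethyl 2-[2-(3,5-dimethoxybenzoyl)-3,5-dimethoxyphenyl]acetate | CCOC(=O)Cc1cc(OC)cc(OC)c1C(=O)c1cc(OC)cc(OC)c1
A4 | alternative 2 | 3-bromo-2-[(3,5-dimethoxyphenyl)(4-methylbenzenesulfonyl)methyl]-5-methoxyphenol | COc1cc(O)c(C(c2cc(OC)cc(OC)c2)S(=O)(=O)c2ccc(C)cc2)c(Br)c1
A5 | alternative 2 | (2R,5R)-1-(4-methoxybenzyl)-2,5-dimethylthiolan-1-ium tetrafluoroborate | C[C@@H]1CC[C@@H](C)[S+]1Cc1ccc(OC)cc1.F[B-](F)(F)F
A6 | alternative 2 | (2R,3R)-4-bromo-3-(3,5-dimethoxyphenyl)-6-methoxy-2-(4-methoxyphenyl)-2,3-dihydro-1-benzofuran | Brc1cc(OC)cc2c1[C@@H](c1cc(OC)cc(OC)c1)[C@H](c1ccc(OC)cc1)O2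
A7 | alternative 3 | triisopropyl({[(1R,2S)-2-[(2R,3R)-3-(3,5-dimethoxyphenyl)-6-methoxy-2-(4-methoxyphenyl)-2,3-dihydro-1-benzofuran-4-yl]-1-(4-methoxyphenyl)but-3-yn-1-yl]oxy}ethynyl)silane | C#C[C@@H](c1cc(OC)cc2c1[C@@H](c1cc(OC)cc(OC)c1)[C@H](c1ccc(OC)cc1)O2)[C@H](c1ccc(OC)cc1)OC#C[Si](C(C)C)(C(C)C)C(C)C
A8 | alternative 3 | 3,3-diethoxyprop-1-yne | CCOC(OCC)C#C
A9 | alternative 3 | [(2R,3R)-5-(diethoxymethyl)-3-[(2R,3R)-3-(3,5-dimethoxyphenyl)-6-methoxy-2-(4-methoxyphenyl)-2,3-dihydro-1-benzofuran-4-yl]-2-(4-methoxyphenyl)-2,3-dihydro-1-benzofuran-7-yl]triisopropylsilane | CCOC(OCC)c1cc([Si](C(C)C)(C(C)C)C(C)C)c2c(c1)[C@@H](c1cc(OC)cc3c1[C@@H](c1cc(OC)cc(OC)c1)[C@H](c1ccc(OC)cc1)O3)[C@H](c1ccc(OC)cc1)O2
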